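**Assumption:** the stereo-SMILES is taken literally: a trans-decalin (1R,2R,4aR,6R,8aS) with an axial C6 methyl and the dienyl group trans to the acyl group, joined to an L-threonine-derived tetramic acid. This pattern cannot come from a suprafacial Diels–Alder reaction of an all-E polyene, so the decalin is built stepwise.

## Retrosynthetic overview

1. Cut the C3–acyl bond of the tetramic acid: decalin carboxylic acid plus an N-Boc tetramic acid, joined by a light-driven radical C-acylation.
2. Ring B comes from an Ireland–Claisen ring contraction of a trans-fused δ-lactone carrying a (1Z)-trienyl group; this forms C1–C2, the quaternary C1, C2 and the C3=C4 alkene.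
3. The lactone comes from Felkin–Anh reduction of an ynone (aldehyde plus dienyne), then Z-selective semi-hydrogenation.
4. Ring A is bought as (S)-pulegone, degraded to (S)-5-methylcyclohexenone; copper-catalysed vinyl addition and enolate alkylation set C4a and C8a trans,trans against the methyl, then the ketone is removed.
5. Ring order: ring A (chiral pool), temporary lactone ring, ring B (Claisen); the tetramic acid ring is made separately from Boc-Thr(tBu)-OH.

Decalin numbering (C1–C8a) is used in the "Why" lines.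

## Route

Step 1
Reactants: 1 (S)-(−)-pulegone
Product: 2 (6S)-2,2,6-trimethyl-1-oxaspiro[2.5]octan-4-one
Conditions: H2O2 (30%), NaOH (cat.), MeOH, 0 °C → rt
Reagents that add atoms: hydrogen peroxide, OO
Why: Weitz–Scheffer nucleophilic epoxidation of the tetrasubstituted enone; the bought methyl stereocentre is untouched and the new spiro centre is destroyed in step 2.

Step 2
Reactants: 2 (6S)-2,2,6-trimethyl-1-oxaspiro[2.5]octan-4-one
Product: 3 (5S)-5-methyl-2-(phenylsulfanyl)cyclohexan-1-one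
Conditions: PhSNa, THF, reflux; H2O
Reagents that add atoms: sodium benzenethiolate, [Na+].[S-]c1ccccc1
Why: thiolate opens the epoxide at the α-carbon and the β-alkoxide fragments by retro-aldol loss of acetone (known degradation of pulegone oxide), giving the α-phenylthio ketone on the side remote from the methyl.

Step 3
Reactants: 3 (5S)-5-methyl-2-(phenylsulfanyl)cyclohexan-1-one
Product: 5 (5S)-5-methylcyclohex-2-en-1-one, via sulfoxide 4 (not isolated)
Conditions: mCPBA, CH2Cl2, −78 °C; then PhMe, 110 °C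
Reagents that add atoms: none
Why: sulfide oxidation followed by thermal syn-elimination of the sulfoxide gives the enone regiospecifically without touching the methyl centre.

Step 4
Reactants: 5 (5S)-5-methylcyclohex-2-en-1-one; 6 vinylmagnesium bromide; 7 methyl bromoacetate
Product: 9 methyl 2-[(1R,2R,4S)-2-ethenyl-4-methyl-6-oxocyclohexyl]acetate, via magnesium enolate 8 (not isolated)
Conditions: CuBr·SMe2 (10 mol%), THF, −78 °C; then 7, DMPU, −78 → 0 °C
Reagents that add atoms: none
Why: tandem conjugate addition–enolate alkylation; the vinyl copper reagent attacks axially anti to the methyl (sets C4a, 3,5-trans) and the enolate is alkylated anti to the new vinyl group (sets C8a, 2,3-trans), which gives the axial-methyl relationship of the target.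

Step 5
Reactants: 9 methyl 2-[(1R,2R,4S)-2-ethenyl-4-methyl-6-oxocyclohexyl]acetate
Product: 11 methyl 2-[(1R,2R,4R)-2-ethenyl-4-methylcyclohexyl]acetate, via tosylhydrazone 10 (not isolated)
Conditions: TsNHNH2, EtOH, 40 °C; then catecholborane, CHCl3, 0 °C; NaOAc·3H2O, 60 °C
Reagents that add atoms: none
Why: Kabalka-type reductive deoxygenation of the tosylhydrazone (hydride addition, loss of sulfinate and N2) removes the ketone under near-neutral conditions that spare the ester and vinyl group and do not epimerise C8a.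

Step 6
Reactants: 11 methyl 2-[(1R,2R,4R)-2-ethenyl-4-methylcyclohexyl]acetate
Product: 12 methyl 2-[(1S,2R,4R)-2-ethenyl-4-methylcyclohexyl]propanoate
Conditions: LiN(iPr)2, THF, −78 °C; MeI
Reagents that add atoms: iodomethane, CI
Why: ester enolate alkylation installs the future C1 methyl; the new α-centre is formed as a mixture, which does not matter because it becomes sp2 in step 13.

Step 7
Reactants: 12 methyl 2-[(1S,2R,4R)-2-ethenyl-4-methylcyclohexyl]propanoate
Product: 13 methyl 2-[(1S,2S,4R)-2-formyl-4-methylcyclohexyl]propanoate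
Conditions: O3, CH2Cl2/MeOH, −78 °C; Me2S
Reagents that add atoms: ozone, [O-][O+]=O
Why: ozonolysis of the only alkene with neutral reductive work-up gives the aldehyde (future C4) without epimerising C4a.

Step 8
Reactants: 14 (2E,4E)-hexa-2,4-dienal
Product: 15 (3E,5E)-hepta-3,5-dien-1-yne
Conditions: Me3SiCHN2, LiN(iPr)2, THF, −78 °C → rt
Reagents that add atoms: (trimethylsilyl)diazomethane, C[Si](C)(C)C=[N+]=[N-]
Why: Colvin homologation (Peterson elimination, loss of N2, 1,2-hydrogen shift of the alkylidene carbene) converts the enal into the terminal alkyne with both E double bonds intact.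

Step 9
Reactants: 13 methyl 2-[(1S,2S,4R)-2-formyl-4-methylcyclohexyl]propanoate; 15 (3E,5E)-hepta-3,5-dien-1-yne
Product: 17 methyl 2-[(1S,2S,4R)-2-[(4E,6E)-1-hydroxyocta-4,6-dien-2-yn-1-yl]-4-methylcyclohexyl]propanoate, via lithium acetylide 16 (not isolated)
Conditions: n-BuLi, THF, −78 °C; then 13, −78 °C; AcOH quench
Reagents that add atoms: none
Why: lithium acetylide 1,2-addition to the aldehyde at low temperature outpaces ester attack and enolisation; the carbinol mixture is irrelevant because it is oxidised in step 10.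

Step 10
Reactants: 17 methyl 2-[(1S,2S,4R)-2-[(4E,6E)-1-hydroxyocta-4,6-dien-2-yn-1-yl]-4-methylcyclohexyl]propanoate
Product: 18 methyl 2-[(1S,2S,4R)-4-methyl-2-[(4E,6E)-octa-4,6-dien-2-ynoyl]cyclohexyl]propanoate
Conditions: Dess–Martin periodinane, pyridine, CH2Cl2, 0 °C
Reagents that add atoms: none
Why: buffered Dess–Martin oxidation of the propargylic alcohol gives the ynone without isomerising the diene or epimerising the α-carbon.

Step 11
Reactants: 18 methyl 2-[(1S,2S,4R)-4-methyl-2-[(4E,6E)-octa-4,6-dien-2-ynoyl]cyclohexyl]propanoate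
Product: 20 (1S,4aS,7R,8aS)-1-[(3E,5E)-hepta-3,5-dien-1-yn-1-yl]-4,7-dimethyl-1,4,4a,5,6,7,8,8a-octahydro-3H-isochromen-3-one, via lithium alkoxide 19 (not isolated)
Conditions: LiBH(s-Bu)3, THF, −78 °C; then rt; aq. NH4Cl
Reagents that add atoms: none
Why: Felkin–Anh 1,2-reduction, with the bulky hydride attacking anti to the more branched ring carbon (C8a), sets the carbinol centre (temporary C4, alkynyl equatorial), and the alkoxide closes the trans-fused δ-lactone by acyl substitution on the neighbouring methyl ester.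

Step 12
Reactants: 20 (1S,4aS,7R,8aS)-1-[(3E,5E)-hepta-3,5-dien-1-yn-1-yl]-4,7-dimethyl-1,4,4a,5,6,7,8,8a-octahydro-3H-isochromen-3-one
Product: 21 (1R,4aS,7R,8aS)-1-[(1Z,3E,5E)-hepta-1,3,5-trien-1-yl]-4,7-dimethyl-1,4,4a,5,6,7,8,8a-octahydro-3H-isochromen-3-one
Conditions: H2 (1 atm), Pd/CaCO3 poisoned with Pb(OAc)2, quinoline, EtOAc, rt
Reagents that add atoms: none
Why: Lindlar semi-hydrogenation adds H2 syn to the alkyne only, giving the Z alkene that later places the dienyl group trans to the carboxyl.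

Step 13
Reactants: 21 (1R,4aS,7R,8aS)-1-[(1Z,3E,5E)-hepta-1,3,5-trien-1-yl]-4,7-dimethyl-1,4,4a,5,6,7,8,8a-octahydro-3H-isochromen-3-one
Product: 24 (1R,2R,4aR,6R,8aS)-1,6-dimethyl-2-[(1E,3E)-penta-1,3-dien-1-yl]-1,2,4a,5,6,7,8,8a-octahydronaphthalene-1-carboxylic acid, via silyl ketene acetal 22 (not isolated), via silyl ester 23 (not isolated)
Conditions: KN(SiMe3)2, t-BuMe2SiCl, THF–DMPU, −78 °C; PhMe, 110 °C; then 1 M HCl, THF
Reagents that add atoms: none
Why: ring-contracting Ireland–Claisen rearrangement through a ring-enforced boat [3,3] transition state; the C1–C2 bond forms on the lactone face carrying the trienyl group, so the carboxyl ends cis to H-8a with the methyl axial (C1), the Z alkene puts the dienyl group trans to the carboxyl (C2), and C3=C4 forms where the C–O bond breaks.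

Step 14
Reactants: 25 N-(tert-butoxycarbonyl)-O-tert-butyl-L-threonine; 26 Meldrum's acid
Product: 28 tert-butyl (2S)-2-[(1R)-1-tert-butoxyethyl]-3,5-dioxopyrrolidine-1-carboxylate, via acyl Meldrum's acid 27 (not isolated)
Conditions: DCC, DMAP, CH2Cl2, 0 °C → rt; then EtOAc, reflux
Reagents that add atoms: none
Why: Jouin tetramic acid synthesis; C-acylation of Meldrum's acid, then thermal loss of acetone and CO2 to an acylketene that is trapped by the carbamate nitrogen, keeping both threonine stereocentres.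

Step 15
Reactants: 24 (1R,2R,4aR,6R,8aS)-1,6-dimethyl-2-[(1E,3E)-penta-1,3-dien-1-yl]-1,2,4a,5,6,7,8,8a-octahydronaphthalene-1-carboxylic acid; 28 tert-butyl (2S)-2-[(1R)-1-tert-butoxyethyl]-3,5-dioxopyrrolidine-1-carboxylate
Product: 30 tert-butyl (2S)-2-[(1R)-1-tert-butoxyethyl]-4-{[(1R,2R,4aR,6R,8aS)-1,6-dimethyl-2-[(1E,3E)-penta-1,3-dien-1-yl]-1,2,4a,5,6,7,8,8a-octahydronaphthalen-1-yl]carbonyl}-3-hydroxy-5-oxo-2,5-dihydro-1H-pyrrole-1-carboxylate, via acyl imidazolide 29 (not isolated)
Conditions: CDI, MeCN, rt; then 28, DBU, 1,4-dimethyl-1,2,4-triazolium iodide (20 mol%), fac-Ir(ppy)3 = Ir(C11H8N)3 (1 mol%), 450 nm LEDs, rt; aq. citric acid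
Reagents that add atoms: none
Why: Proposed new method: the triazolylidene converts the hindered acyl imidazolide into an acyl azolium, which the excited trivalent iridium complex reduces to a persistent ketyl-type radical; the resulting tetravalent iridium oxidises the tetramate enolate to its C3 radical, and polarity-matched radical–radical coupling followed by loss of the carbene forges the C3–acyl bond under neutral, redox-neutral conditions (any O-acyl product re-enters through the azolium); the closest known reactions are carbene/photoredox ketone synthesis from acyl imidazoles with alkyl radicals and the DMAP-mediated O-to-C acyl shift of 4-O-acyl tetramates, which fails for α-quaternary acyl groups.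

Step 16
Reactants: 30 N-Boc-O-tert-butyl protected target
Product: 31 CNP0298257.3
Conditions: CF3CO2H/CH2Cl2 (1:3), 0 °C → rt
Reagents that add atoms: none
Why: acidolysis removes the Boc group and the tert-butyl ether in one operation (loss of isobutene and CO2) without touching any stereocentre.

## Compound list

1 | (5S)-5-methyl-2-(propan-2-ylidene)cyclohexan-1-one, (S)-(−)-pulegone | C[C@H]1CCC(=C(C)C)C(=O)C1 | starting material
2 | (6S)-2,2,6-trimethyl-1-oxaspiro[2.5]octan-4-one (pulegone oxide, both spiro epimers) | C[C@H]1CCC2(OC2(C)C)C(=O)C1 | intermediate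
3 | (5S)-5-methyl-2-(phenylsulfanyl)cyclohexan-1-one (both C2 epimers) | C[C@H]1CCC(Sc2ccccc2)C(=O)C1 | intermediate
4 | (5S)-5-methyl-2-(phenylsulfinyl)cyclohexan-1-one | C[C@H]1CCC(S(=O)c2ccccc2)C(=O)C1 | intermediate (not isolated)
5 | (5S)-5-methylcyclohex-2-en-1-one | C[C@H]1CC=CC(=O)C1 | intermediate
6 | vinylmagnesium bromide | C=C[Mg]Br | starting material
7 | methyl bromoacetate | COC(=O)CBr | starting material
8 | bromomagnesium (3R,5S)-3-ethenyl-5-methylcyclohex-1-en-1-olate | C=C[C@H]1C[C@H](C)CC(O[Mg]Br)=C1 | intermediate (not isolated)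
9 | methyl 2-[(1R,2R,4S)-2-ethenyl-4-methyl-6-oxocyclohexyl]acetate (vinyl trans to methyl and trans to the acetate arm) | C=C[C@H]1C[C@H](C)CC(=O)[C@@H]1CC(=O)OC | intermediate
10 | 4-methylbenzenesulfonylhydrazone of 9 | C=C[C@H]1C[C@H](C)CC(=NNS(=O)(=O)c2ccc(C)cc2)[C@@H]1CC(=O)OC | intermediate (not isolated)
11 | methyl 2-[(1R,2R,4R)-2-ethenyl-4-methylcyclohexyl]acetate | C=C[C@H]1C[C@H](C)CC[C@@H]1CC(=O)OC | intermediate
12 | methyl 2-[(1S,2R,4R)-2-ethenyl-4-methylcyclohexyl]propanoate (both epimers at the propanoate α-carbon) | C=C[C@H]1C[C@H](C)CC[C@@H]1C(C)C(=O)OC | intermediate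
13 | methyl 2-[(1S,2S,4R)-2-formyl-4-methylcyclohexyl]propanoate (both α-epimers) | O=C[C@H]1C[C@H](C)CC[C@@H]1C(C)C(=O)OC | intermediate
14 | (2E,4E)-hexa-2,4-dienal (sorbaldehyde) | C/C=C/C=C/C=O | starting material
15 | (3E,5E)-hepta-3,5-dien-1-yne | C#C/C=C/C=C/C | intermediate
16 | lithium (3E,5E)-hepta-3,5-dien-1-yn-1-ide | [Li]C#C/C=C/C=C/C | intermediate (not isolated)
17 | methyl 2-[(1S,2S,4R)-2-[(4E,6E)-1-hydroxyocta-4,6-dien-2-yn-1-yl]-4-methylcyclohexyl]propanoate (carbinol epimers) | C/C=C/C=C/C#CC(O)[C@H]1C[C@H](C)CC[C@@H]1C(C)C(=O)OC | intermediate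
18 | methyl 2-[(1S,2S,4R)-4-methyl-2-[(4E,6E)-octa-4,6-dien-2-ynoyl]cyclohexyl]propanoate | C/C=C/C=C/C#CC(=O)[C@H]1C[C@H](C)CC[C@@H]1C(C)C(=O)OC | intermediate
19 | lithium alkoxide of methyl 2-[(1S,2S,4R)-2-[(1S,4E,6E)-1-hydroxyocta-4,6-dien-2-yn-1-yl]-4-methylcyclohexyl]propanoate | C/C=C/C=C/C#C[C@@H](O[Li])[C@H]1C[C@H](C)CC[C@@H]1C(C)C(=O)OC | intermediate (not isolated)
20 | (1S,4aS,7R,8aS)-1-[(3E,5E)-hepta-3,5-dien-1-yn-1-yl]-4,7-dimethyl-1,4,4a,5,6,7,8,8a-octahydro-3H-isochromen-3-one (trans-fused; C4 epimers) | CC1C(=O)O[C@H](C#C/C=C/C=C/C)[C@H]2C[C@H](C)CC[C@@H]21 | intermediate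
21 | (1R,4aS,7R,8aS)-1-[(1Z,3E,5E)-hepta-1,3,5-trien-1-yl]-4,7-dimethyl-1,4,4a,5,6,7,8,8a-octahydro-3H-isochromen-3-one (C4 epimers) | CC1C(=O)O[C@H](/C=C\C=C\C=C\C)[C@H]2C[C@H](C)CC[C@@H]21 | intermediate
22 | tert-butyldimethylsilyl ketene acetal of 21 | CC1=C(O[Si](C)(C)C(C)(C)C)O[C@H](/C=C\C=C\C=C\C)[C@H]2C[C@H](C)CC[C@@H]21 | intermediate (not isolated)
23 | tert-butyldimethylsilyl ester of 24 | C/C=C/C=C/[C@@H]1C=C[C@H]2C[C@H](C)CC[C@@H]2[C@@]1(C)C(=O)O[Si](C)(C)C(C)(C)C | intermediate (not isolated)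
24 | (1R,2R,4aR,6R,8aS)-1,6-dimethyl-2-[(1E,3E)-penta-1,3-dien-1-yl]-1,2,4a,5,6,7,8,8a-octahydronaphthalene-1-carboxylic acid | C/C=C/C=C/[C@@H]1C=C[C@H]2C[C@H](C)CC[C@@H]2[C@@]1(C)C(=O)O | intermediate
25 | N-(tert-butoxycarbonyl)-O-tert-butyl-L-threonine | C[C@@H](OC(C)(C)C)[C@H](NC(=O)OC(C)(C)C)C(=O)O | starting material
26 | 2,2-dimethyl-1,3-dioxane-4,6-dione (Meldrum's acid) | CC1(C)OC(=O)CC(=O)O1 | starting material
27 | 5-[N-Boc-O-tert-butyl-L-threonyl] Meldrum's acid | C[C@@H](OC(C)(C)C)[C@H](NC(=O)OC(C)(C)C)C(=O)C1C(=O)OC(C)(C)OC1=O | intermediate (not isolated)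
28 | tert-butyl (2S)-2-[(1R)-1-tert-butoxyethyl]-3,5-dioxopyrrolidine-1-carboxylate | CC(C)(C)OC(=O)N1C(=O)CC(=O)[C@@H]1[C@@H](C)OC(C)(C)C | intermediate
29 | 1-acylimidazole (imidazolide) of acid 24 | C/C=C/C=C/[C@@H]1C=C[C@H]2C[C@H](C)CC[C@@H]2[C@@]1(C)C(=O)n1ccnc1 | intermediate (not isolated)
30 | N-Boc-O-tert-butyl protected target (3-acyl tetramic acid, enol form) | C/C=C/C=C/[C@@H]1C=C[C@H]2C[C@H](C)CC[C@@H]2[C@@]1(C)C(=O)C1=C(O)[C@H]([C@@H](C)OC(C)(C)C)N(C(=O)OC(C)(C)C)C1=O | intermediate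
31 | CNP0298257.3, (5S)-3-{[(1R,2R,4aR,6R,8aS)-1,6-dimethyl-2-[(1E,3E)-penta-1,3-dien-1-yl]-1,2,4a,5,6,7,8,8a-octahydronaphthalen-1-yl]carbonyl}-4-hydroxy-5-[(1R)-1-hydroxyethyl]-1,5-dihydro-2H-pyrrol-2-one | C/C=C/C=C/[C@@H]1C=C[C@H]2C[C@H](C)CC[C@@H]2[C@@]1(C)C(=O)C1=C(O)[C@H]([C@@H](C)O)NC1=O | target

## Step count and risks

Total step count: 16. Longest linear sequence: 14 steps (steps 1–7, 9–13, 15 and 16; steps 8 and 14 are branch steps).

**Step 11 (Felkin–Anh reduction and lactonisation).** Facial selectivity at the ynone may be modest, and only the epimer with the alkynyl group equatorial gives the correct Claisen outcome. Fallback: set out from 17, whose major epimer from the direct acetylide addition has the opposite carbinol configuration. Saponify it (LiOH, THF/H2O) to 2-[(1S,2S,4R)-2-[(1R,4E,6E)-1-hydroxyocta-4,6-dien-2-yn-1-yl]-4-methylcyclohexyl]propanoic acid F1, then close the ring by Mitsunobu lactonisation (PPh3, DIAD, PhMe), which inverts the propargylic centre. This comes back to the route at 20, setting the centre by stereospecific inversion instead of reagent approach control.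

**Step 13 (Ireland–Claisen ring contraction).** The boat transition state carries a Z (inside) trienyl group next to the ring A methylene and a trans ring fusion, so it may be slow or lose to a 1,5-hydrogen shift. Fallback: set out from 12 and come back at 24 by an open-chain Claisen followed by ring-closing metathesis.
- Saponify 12 to 2-[(1S,2R,4R)-2-ethenyl-4-methylcyclohexyl]propanoic acid F2.
- Esterify (DCC, DMAP) with (2E,4E,6E)-octa-2,4,6-trien-1-ol F3, made from 14 by Horner–Wadsworth–Emmons homologation and i-Bu2AlH reduction, to give the trienyl ester F4.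
- Run an acyclic Ireland–Claisen rearrangement (LiN(iPr)2, Me3SiCl, THF, −78 °C → rt; chair transition state) to 2-[(1S,2R,4R)-2-ethenyl-4-methylcyclohexyl]-2-methyl-3-[(1E,3E)-penta-1,3-dien-1-yl]pent-4-enoic acid F5.
- Close ring B by metathesis of the two terminal vinyl groups with the second-generation Hoveyda–Grubbs catalyst, RuCl2(C21H26N2)(=CH-C6H4-2-OiPr).

Stereocontrol at C1 and C2 is weaker here, so the wanted diastereomer of F5 would have to be separated.

**Step 15 (light-driven carbene/photoredox C-acylation, the proposed new step).** The hindered acyl azolium may form slowly, the diene may be sensitised, or O-acylation may dominate. Fallback with known chemistry (Lacey–Dieckmann): set out from 24 and come back at 31.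
- Activate 24 with CDI to the imidazolide 29 and C-acylate Meldrum's acid 26 (DMAP, CH2Cl2) to the acyl Meldrum's acid F6.
- Heat F6 with commercial methyl O-tert-butyl-L-threoninate F7 (PhMe, 90 °C) to the β-ketoamide F8 through the acylketene.
- Cyclise with NaOMe in MeOH (Dieckmann) to the O-tert-butyl tetramic acid F9.
- Cleave the ether with CF3CO2H/CH2Cl2 to give 31.

Further compounds
F1 | step 11 | 2-[(1S,2S,4R)-2-[(1R,4E,6E)-1-hydroxyocta-4,6-dien-2-yn-1-yl]-4-methylcyclohexyl]propanoic acid | C/C=C/C=C/C#C[C@H](O)[C@H]1C[C@H](C)CC[C@@H]1C(C)C(=O)O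
F2 | step 13 | 2-[(1S,2R,4R)-2-ethenyl-4-methylcyclohexyl]propanoic acid | C=C[C@H]1C[C@H](C)CC[C@@H]1C(C)C(=O)O
F3 | step 13 | (2E,4E,6E)-octa-2,4,6-trien-1-ol | C/C=C/C=C/C=C/CO
F4 | step 13 | (2E,4E,6E)-octa-2,4,6-trien-1-yl 2-[(1S,2R,4R)-2-ethenyl-4-methylcyclohexyl]propanoate | C=C[C@H]1C[C@H](C)CC[C@@H]1C(C)C(=O)OC/C=C/C=C/C=C/C
F5 | step 13 | 2-[(1S,2R,4R)-2-ethenyl-4-methylcyclohexyl]-2-methyl-3-[(1E,3E)-penta-1,3-dien-1-yl]pent-4-enoic acid (C2 and C3 configured as C1 and C2 of 24) | C=C[C@H]1C[C@H](C)CC[C@@H]1[C@@](C)(C(=O)O)[C@@H](C=C)/C=C/C=C/C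
F6 | step 15 | 5-{[(1R,2R,4aR,6R,8aS)-1,6-dimethyl-2-[(1E,3E)-penta-1,3-dien-1-yl]-1,2,4a,5,6,7,8,8a-octahydronaphthalen-1-yl]carbonyl}-2,2-dimethyl-1,3-dioxane-4,6-dione | C/C=C/C=C/[C@@H]1C=C[C@H]2C[C@H](C)CC[C@@H]2[C@@]1(C)C(=O)C3C(=O)OC(C)(C)OC3=O
F7 | step 15 | methyl O-tert-butyl-L-threoninate | C[C@@H](OC(C)(C)C)[C@H](N)C(=O)OC
F8 | step 15 | methyl N-{3-[(1R,2R,4aR,6R,8aS)-1,6-dimethyl-2-[(1E,3E)-penta-1,3-dien-1-yl]-1,2,4a,5,6,7,8,8a-octahydronaphthalen-1-yl]-3-oxopropanoyl}-O-tert-butyl-L-threoninate | C/C=C/C=C/[C@@H]1C=C[C@H]2C[C@H](C)CC[C@@H]2[C@@]1(C)C(=O)CC(=O)N[C@@H]([C@@H](C)OC(C)(C)C)C(=O)OC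
F9 | step 15 | O-tert-butyl ether of 31 | C/C=C/C=C/[C@@H]1C=C[C@H]2C[C@H](C)CC[C@@H]2[C@@]1(C)C(=O)C3=C(O)[C@H]([C@@H](C)OC(C)(C)C)NC3=O
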